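**Retrosynthetic overview**
1. Target 16 ⇐ acylation of O3 ⇐ Evans–Tishchenko reduction (O5 ester and C3 carbinol together) ⇐ β-hydroxylation at C5 of tricyclic dienedione 12.
2. 12 ⇐ cyclobutane bond C1–C2, made by oxidative coupling of the two enolate carbons of the cis-fused bicyclic bis-enone 10 (key step).
3. 10 ⇐ allylic oxidation ⇐ ring-closing metathesis (seven-membered ring) ⇐ vinyl ketone 8 ⇐ Johnson–Claisen rearrangement (sets the cis ring fusion) ⇐ allylic alcohol 5.
4. 5 ⇐ CBS reduction ⇐ enone 4 ⇐ organocatalytic Michael/aldol annulation of aldehyde 1 with pent-1-en-3-one 2 (six-membered ring, first stereocentre).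
5. Ring order: six-membered, then seven-membered, then four-membered.

Assumption: 3,3-dimethylpent-4-enal (1) is bought as such (catalogue compound; otherwise one i-Bu2AlH reduction from bulk methyl 3,3-dimethylpent-4-enoate).
Locants: 9–11 use benzo[7]annulene numbering; 12–16 use tricyclo[5.4.0.0²,⁸]undecane numbering.

Step 1
Reactants: 1 3,3-dimethylpent-4-enal; 2 pent-1-en-3-one
Product: 4 (4R)-2-methyl-4-(2-methylbut-3-en-2-yl)cyclohex-2-en-1-one, via keto-aldehyde 3 (not isolated)
Conditions: (S)-2-[methoxy(diphenyl)methyl]pyrrolidine (5 mol%), ethyl 3,4-dihydroxybenzoate (20 mol%), neat, 4 °C; then i-PrOH, LiOH (0.2 equiv), 25 °C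
Reagents that add atoms: none
Why: Enamine Michael addition of the aldehyde to the vinyl ketone, in which the (S)-prolinol ether shields one enamine face and sets the aldehyde α-carbon (S in 3, R in 4 by CIP change), followed by intramolecular aldol condensation of the ethyl-ketone CH2 onto the aldehyde (Robinson-type annulation).

Step 2
Reactants: 4 (4R)-2-methyl-4-(2-methylbut-3-en-2-yl)cyclohex-2-en-1-one
Product: 5 (1S,4R)-2-methyl-4-(2-methylbut-3-en-2-yl)cyclohex-2-en-1-ol
Conditions: (R)-1-methyl-3,3-diphenyltetrahydro-1H,3H-pyrrolo[1,2-c][1,3,2]oxazaborole (0.2 equiv), catecholborane (1.5 equiv), toluene, −78 °C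
Reagents that add atoms: none
Why: Corey–Bakshi–Shibata reduction in which the α-methyl enone C=C acts as the large group, so the (R)-oxazaborolidine gives the (1S)-alcohol with OH cis to the C4 side chain under reagent control, while catecholborane at −78 °C leaves the vinyl group alone.

Step 3
Reactants: 5 (1S,4R)-2-methyl-4-(2-methylbut-3-en-2-yl)cyclohex-2-en-1-ol
Product: 6 ethyl (2RS)-2-[(1S,6R)-2-methyl-6-(2-methylbut-3-en-2-yl)cyclohex-2-en-1-yl]propanoate
Conditions: EtC(OEt)3 (6 equiv), EtCO2H (0.1 equiv), xylenes, 140 °C, EtOH distilled off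
Reagents that add atoms: triethyl orthopropionate CCC(OCC)(OCC)OCC
Why: Johnson–Claisen rearrangement, suprafacial from the pseudoaxial C–O bond, so the propanoate carbon arrives on the face that carried the oxygen, cis to the neighbouring 1,1-dimethylallyl group, and the alkene moves to where the enone is needed (the propanoate α-centre is a mixture and is erased in step 7).

Step 4
Reactants: 6 ethyl (2RS)-2-[(1S,6R)-2-methyl-6-(2-methylbut-3-en-2-yl)cyclohex-2-en-1-yl]propanoate
Product: 8 (4RS)-4-[(1S,6R)-2-methyl-6-(2-methylbut-3-en-2-yl)cyclohex-2-en-1-yl]pent-1-en-3-one, via Weinreb amide 7 (not isolated)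
Conditions: MeNH(OMe)·HCl (1.6 equiv), i-PrMgCl (3.2 equiv), THF, −20 °C; then CH2=CHMgBr (2.0 equiv), 0 °C; inverse quench into cold 1 M HCl
Reagents that add atoms: vinylmagnesium bromide C=C[Mg]Br
Why: One-pot Weinreb ketone synthesis, in which the magnesium amide turns the ester into the N-methoxy-N-methylamide and its chelated adduct with the vinyl Grignard reagent stops at the ketone; no ring stereocentre is touched.

Step 5
Reactants: 8 (4RS)-4-[(1S,6R)-2-methyl-6-(2-methylbut-3-en-2-yl)cyclohex-2-en-1-yl]pent-1-en-3-one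
Product: 9 (4aR,9aS,9RS)-1,5,5,9-tetramethyl-3,4,4a,5,9,9a-hexahydro-8H-benzo[7]annulen-8-one
Conditions: second-generation Hoveyda–Grubbs catalyst (H2IMes)Cl2Ru=CH(C6H4-2-O-i-Pr) (5 mol%), toluene, 0.005 M, 80 °C
Reagents that add atoms: none
Why: Ring-closing metathesis of the enone vinyl group with the neopentyl vinyl group closes the cycloheptenone as the cis alkene, cis-fused because the two arms are cis on the cyclohexene, while the trisubstituted ring alkene stays out.

Step 6
Reactants: 9 (4aR,9aS,9RS)-1,5,5,9-tetramethyl-3,4,4a,5,9,9a-hexahydro-8H-benzo[7]annulen-8-one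
Product: 10 (4aR,9aS,9RS)-1,5,5,9-tetramethyl-4a,5,9,9a-tetrahydro-3H-benzo[7]annulene-3,8(4H)-dione
Conditions: Rh2(cap)4 (dirhodium tetracaprolactamate, 1 mol%), t-BuOOH (70% aq., 5 equiv), NaHCO3, CH2Cl2, 25 °C
Reagents that add atoms: tert-butyl hydroperoxide CC(C)(C)OO
Why: Allylic C–H oxidation at the only allylic methylene (C3, next to the unsubstituted alkene carbon), the same regiochemistry as 1-methylcyclohexene to 3-methylcyclohex-2-enone and α-pinene to verbenone; no stereocentre is touched.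

Step 7
Reactants: 10 (4aR,9aS,9RS)-1,5,5,9-tetramethyl-4a,5,9,9a-tetrahydro-3H-benzo[7]annulene-3,8(4H)-dione
Product: 12 (1R,2R,7S,8R)-2,6,6,9-tetramethyltricyclo[5.4.0.0²,⁸]undeca-4,9-diene-3,11-dione, via dilithium bis-enolate 11 (not isolated)
Conditions: LiN(i-Pr)2 (2.3 equiv), THF, −78 °C, 1 h; then Fe(acac)3 (2.3 equiv), THF, −78 → 0 °C, 0.005 M
Reagents that add atoms: none
Why: Proposed new method: intramolecular oxidative enolate coupling, in which kinetic α′-deprotonation of both enones (C4 and C9 of 10) gives the bis-enolate, trivalent iron oxidises one enolate to an α-keto radical that is trapped by the other enolate carbon four atoms away before the second oxidation, so two nucleophilic α-carbons are joined into the cyclobutane; because both carbons sit on cis arms of a cis-fused bicycle the bond can form on one face only, which fixes C1 and C2 (both R) relative to C7 and C8, and the closest known reactions are the Saegusa (CuCl2) and Baran (Fe(acac)3) intramolecular couplings of dienolates, including cyclobutane-1,2-dicarboxylates from adipate dienolates.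

Step 8
Reactants: 12 (1R,2R,7S,8R)-2,6,6,9-tetramethyltricyclo[5.4.0.0²,⁸]undeca-4,9-diene-3,11-dione
Product: 14 (1R,2R,5R,7S,8R)-5-hydroxy-2,6,6,9-tetramethyltricyclo[5.4.0.0²,⁸]undec-9-ene-3,11-dione, via pinacol boronate 13 (not isolated)
Conditions: CuCl (5 mol%), NaOt-Bu (10 mol%), (R)-1-[(SP)-2-(diphenylphosphino)ferrocenyl]ethyldicyclohexylphosphine (6 mol%), B2pin2 (1.2 equiv), MeOH (2 equiv), THF, 0 °C; then NaBO3·4H2O, THF/H2O, 25 °C
Reagents that add atoms: sodium perborate tetrahydrate [Na+].[Na+].O[B-]1(O)OO[B-](O)(O)OO1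
Why: Copper-catalysed conjugate borylation then stereoretentive perborate oxidation, in which borylcopper adds to the disubstituted cycloheptenone and not the bridged β,β-disubstituted cyclohexenone, and since the enone bridge lies in the local mirror plane of 12 the chiral ligand selects the face and sets C5 as R (the ligand antipode gives the C5 epimer).

Step 9
Reactants: 14 (1R,2R,5R,7S,8R)-5-hydroxy-2,6,6,9-tetramethyltricyclo[5.4.0.0²,⁸]undec-9-ene-3,11-dione
Product: 15 (1R,2R,3R,5R,7S,8R)-3-hydroxy-2,6,6,9-tetramethyl-11-oxotricyclo[5.4.0.0²,⁸]undec-9-en-5-yl 3-methylbut-2-enoate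
Conditions: SmI2 (0.3 equiv) premixed with 3-methylbut-2-enal (8 equiv), THF, −10 °C, then 14
Reagents that add atoms: 3-methylbut-2-enal CC(C)=CC=O
Why: Evans–Tishchenko reduction, in which the samarium-bound hemiacetal of the C5 hydroxyl and the enal passes its hydride to the C3 ketone from the face of the C5 oxygen, giving the 1,3-anti (trans) diol with C3 as R and the 3-methylbut-2-enoate already on O5.

Step 10
Reactants: 15 (1R,2R,3R,5R,7S,8R)-3-hydroxy-2,6,6,9-tetramethyl-11-oxotricyclo[5.4.0.0²,⁸]undec-9-en-5-yl 3-methylbut-2-enoate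
Product: 16 (1R,2R,3R,5R,7S,8R)-2,6,6,9-tetramethyl-3-[(3-methylbutanoyl)oxy]-11-oxotricyclo[5.4.0.0²,⁸]undec-9-en-5-yl 3-methylbut-2-enoate
Conditions: 3-methylbutanoyl chloride (3 equiv), pyridine, DMAP (0.2 equiv), CH2Cl2, 0 → 25 °C
Reagents that add atoms: 3-methylbutanoyl chloride CC(C)CC(Cl)=O
Why: DMAP-catalysed acylation of the remaining secondary alcohol; no stereocentre is affected.

**Compound list**
1 | 3,3-dimethylpent-4-enal | O=CCC(C)(C)C=C | starting material
2 | pent-1-en-3-one | C=CC(=O)CC | starting material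
3 | (2S)-2-(2-methylbut-3-en-2-yl)-5-oxoheptanal | O=C[C@@H](CCC(=O)CC)C(C)(C)C=C | intermediate
4 | (4R)-2-methyl-4-(2-methylbut-3-en-2-yl)cyclohex-2-en-1-one | O=C1CC[C@@H](C(C)(C)C=C)C=C1C | intermediate
5 | (1S,4R)-2-methyl-4-(2-methylbut-3-en-2-yl)cyclohex-2-en-1-ol | O[C@H]1CC[C@@H](C(C)(C)C=C)C=C1C | intermediate
6 | ethyl (2RS)-2-[(1S,6R)-2-methyl-6-(2-methylbut-3-en-2-yl)cyclohex-2-en-1-yl]propanoate | C1=C(C)[C@@H]([C@@H](CC1)C(C)(C)C=C)C(C)C(=O)OCC | intermediate
7 | (2RS)-N-methoxy-N-methyl-2-[(1S,6R)-2-methyl-6-(2-methylbut-3-en-2-yl)cyclohex-2-en-1-yl]propanamide | C1=C(C)[C@@H]([C@@H](CC1)C(C)(C)C=C)C(C)C(=O)N(C)OC | intermediate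
8 | (4RS)-4-[(1S,6R)-2-methyl-6-(2-methylbut-3-en-2-yl)cyclohex-2-en-1-yl]pent-1-en-3-one | C1=C(C)[C@@H]([C@@H](CC1)C(C)(C)C=C)C(C)C(=O)C=C | intermediate
9 | (4aR,9aS,9RS)-1,5,5,9-tetramethyl-3,4,4a,5,9,9a-hexahydro-8H-benzo[7]annulen-8-one | C1=C(C)[C@H]2[C@@H](CC1)C(C)(C)C=CC(=O)C2C | intermediate
10 | (4aR,9aS,9RS)-1,5,5,9-tetramethyl-4a,5,9,9a-tetrahydro-3H-benzo[7]annulene-3,8(4H)-dione | O=C1C=C(C)[C@H]2[C@@H](C1)C(C)(C)C=CC(=O)C2C | intermediate
11 | dilithium 3,8-bis-enolate of 10 (C3=C4 and C8=C9 enolate double bonds) | [Li]OC1=C[C@@H]2[C@H](C(C)=C1)C(C)=C(O[Li])C=CC2(C)C | intermediate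
12 | (1R,2R,7S,8R)-2,6,6,9-tetramethyltricyclo[5.4.0.0²,⁸]undeca-4,9-diene-3,11-dione | C1=CC(=O)[C@@]2(C)[C@@H]3C(=O)C=C(C)[C@H]2[C@@H]3C1(C)C | intermediate
13 | (1R,2R,5R,7S,8R)-2,6,6,9-tetramethyl-5-(4,4,5,5-tetramethyl-1,3,2-dioxaborolan-2-yl)tricyclo[5.4.0.0²,⁸]undec-9-ene-3,11-dione | CC1(C)OB(OC1(C)C)[C@@H]2CC(=O)[C@@]3(C)[C@@H]4C(=O)C=C(C)[C@H]3[C@@H]4C2(C)C | intermediate
14 | (1R,2R,5R,7S,8R)-5-hydroxy-2,6,6,9-tetramethyltricyclo[5.4.0.0²,⁸]undec-9-ene-3,11-dione | O[C@@H]1CC(=O)[C@@]2(C)[C@@H]3C(=O)C=C(C)[C@H]2[C@@H]3C1(C)C | intermediate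
15 | (1R,2R,3R,5R,7S,8R)-3-hydroxy-2,6,6,9-tetramethyl-11-oxotricyclo[5.4.0.0²,⁸]undec-9-en-5-yl 3-methylbut-2-enoate | CC(C)=CC(=O)O[C@@H]1C[C@@H](O)[C@@]2(C)[C@@H]3C(=O)C=C(C)[C@H]2[C@@H]3C1(C)C | intermediate
16 | (1R,2R,3R,5R,7S,8R)-2,6,6,9-tetramethyl-3-[(3-methylbutanoyl)oxy]-11-oxotricyclo[5.4.0.0²,⁸]undec-9-en-5-yl 3-methylbut-2-enoate | CC(C)=CC(=O)O[C@@H]1C[C@@H](OC(=O)CC(C)C)[C@@]2(C)[C@@H]3C(=O)C=C(C)[C@H]2[C@@H]3C1(C)C | target

**Step count**
Total steps: 10. Longest linear sequence: 10 (the route is fully linear from 1 and 2).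

**Three steps most likely to fail**

Step 7. The four-membered ring closure may lose to oligomerisation or O–C coupling. The fallback replaces the oxidative coupling by a polar alkylation; it sets out from 10 and comes back at 12. Compound 10 is treated with LiN(i-Pr)2 (1.05 equiv) and Me3SiCl at −78 °C, where the cyclohexenone CH2 is deprotonated first, to give the silyl dienol ether F1. NBS then gives the bromo dione F2. KN(SiMe3)2 forms the cycloheptenone enolate, which displaces the α-keto bromide in a 4-exo-tet alkylation to give 12. The bromide configuration does not matter because that centre epimerises through its enol.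

Step 8. The neopentyl β-carbon may resist borylcopper addition, the face selectivity may be low, or the ligand I named may prove to be the wrong antipode (its sense is not established for this substrate and must be checked on the first run). The fallback sets out from 12 and comes back at 14. Nucleophilic epoxidation of the cycloheptenone with t-BuOOH under La(O-i-Pr)3/BINOL/Ph3AsO control (the BINOL enantiomer that delivers the 4S,5S epoxide; 4 Å MS, THF) gives the epoxy ketone F3. Reductive opening of its Cα–O bond with Na[PhSeB(OEt)3] (from (PhSe)2 and NaBH4 in EtOH) gives 14.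

Step 9. The enal may be a poor hydride donor, or the hindered hemiacetal may not form. The fallback sets out from 14 and comes back at 16. The Evans–Tishchenko reduction is run with acetaldehyde (SmI2, 0.3 equiv, THF, −10 °C) to give the hydroxy acetate F4. O3 is acylated with 3-methylbutanoyl chloride (pyridine, DMAP) to the mixed diester F5. The acetate is removed selectively (K2CO3, MeOH, 0 °C) to give the hydroxy 3-methylbutanoate F6. O5 is then esterified with 3-methylbut-2-enoic anhydride and DMAP to reach 16.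

Further compounds
F1 | step 7 | 3-O-trimethylsilyl dienol ether of 10 (C3=C4 and C1=C2 double bonds, ring fusion as in 10) | C[Si](C)(C)OC1=C[C@@H]2[C@H](C(C)=C1)C(C)C(=O)C=CC2(C)C
F2 | step 7 | 4-bromo derivative of 10 (epimers at C4 and C9) | O=C1C=C(C)[C@H]2[C@@H](C1Br)C(C)(C)C=CC(=O)C2C
F3 | step 8 | 4,5-epoxide of 12 (oxirane oxygen on the face of the C5 hydroxyl of 14) | O1[C@@H]2C(=O)[C@@]3(C)[C@@H]4C(=O)C=C(C)[C@H]3[C@@H]4C(C)(C)[C@H]12
F4 | step 9 | (1R,2R,3R,5R,7S,8R)-3-hydroxy-2,6,6,9-tetramethyl-11-oxotricyclo[5.4.0.0²,⁸]undec-9-en-5-yl acetate | CC(=O)O[C@@H]1C[C@@H](O)[C@@]2(C)[C@@H]3C(=O)C=C(C)[C@H]2[C@@H]3C1(C)C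
F5 | step 9 | (1R,2R,3R,5R,7S,8R)-5-acetoxy-2,6,6,9-tetramethyl-11-oxotricyclo[5.4.0.0²,⁸]undec-9-en-3-yl 3-methylbutanoate | CC(=O)O[C@@H]1C[C@@H](OC(=O)CC(C)C)[C@@]2(C)[C@@H]3C(=O)C=C(C)[C@H]2[C@@H]3C1(C)C
F6 | step 9 | (1R,2R,3R,5R,7S,8R)-5-hydroxy-2,6,6,9-tetramethyl-11-oxotricyclo[5.4.0.0²,⁸]undec-9-en-3-yl 3-methylbutanoate | O[C@@H]1C[C@@H](OC(=O)CC(C)C)[C@@]2(C)[C@@H]3C(=O)C=C(C)[C@H]2[C@@H]3C1(C)C
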